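**Plan**

- The target is 3-(3,4-dimethoxyphenyl)propyl 3-(3,4-dimethoxyphenyl)propanoate: two veratrole rings joined by a propyl propanoate chain, with no stereocentre.
- Enabling feature: in each benzene ring the chain sits on C1 and the methoxy groups on the adjacent carbons C3 and C4. C2–C3(OMe)–C4(OMe)–C5 therefore maps onto a symmetrical 2,3-dimethoxybutadiene, and C1/C6 onto a terminal alkyne.
- Retrosynthesis: both arenes are first taken back to 1,4-cyclohexadienes (sp3 carbons at C2 and C5). The bonds C1–C2 and C5–C6 of each ring are then cut (four C–C bonds), and last the ester C–O bond.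
- Forward: the chain is joined first by esterifying two five-carbon alkynes. Both rings then arise together in one twofold cobalt-catalysed [4+2], and a final dehydrogenation makes them aromatic.
- Stereochemistry: there is none to set, and the symmetry of the diene removes any regiochemical choice.

Key step: step 2

Remark: pent-4-ynoic acid, pent-4-yn-1-ol and 2,3-dimethoxybuta-1,3-diene are taken as purchased reagents.

**Route**

Step 1
Reactants: 1 pent-4-ynoic acid; 2 pent-4-yn-1-ol
Product: 4 pent-4-yn-1-yl pent-4-ynoate, via O-acylisourea 3 (not isolated)
Conditions: DCC (N,N'-dicyclohexylcarbodiimide, 1.1 equiv), DMAP (4-dimethylaminopyridine, 10 mol%), CH2Cl2, 0 °C to rt; filtration of the urea, careful concentration (the ester is fairly volatile)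
Reagents that add atoms: none
Why: Steglich esterification, in which DCC turns acid 1 into O-acylisourea 3 and DMAP relays the acyl group to the unhindered primary alcohol 2 faster than the O-to-N acyl shift can occur, while both terminal alkynes are inert to these neutral conditions.

Step 2
Reactants: 4 pent-4-yn-1-yl pent-4-ynoate; 5 2,3-dimethoxybuta-1,3-diene
Product: 8 3-(4,5-dimethoxycyclohexa-1,4-dien-1-yl)propyl 3-(4,5-dimethoxycyclohexa-1,4-dien-1-yl)propanoate, via acyl-side monoadduct 6 (not isolated), via alkoxy-side monoadduct 7 (not isolated)
Conditions: CoBr2(dppe) (10 mol%; dppe = Ph2PCH2CH2PPh2), Zn powder (20 mol%), ZnI2 (20 mol%), 5 (3.5 equiv), slow addition of 4, CH2Cl2, rt; filtration through Et3N-deactivated silica, excess 5 removed in vacuo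
Reagents that add atoms: none
Why: This is the cobalt-catalysed neutral Diels–Alder reaction of an unactivated terminal alkyne with a 2,3-disubstituted buta-1,3-diene, run at both ends of one substrate: Zn reduces the divalent cobalt of CoBr2(dppe) to monovalent cobalt and ZnI2 abstracts bromide, opening sites for the s-cis diene and the alkyne. Oxidative cyclisation of the two bound π-systems forms the first C–C bond and a trivalent-cobalt allyl/vinyl metallacycle, and reductive elimination forms the second C–C bond and releases the 1,4-cyclohexadiene, so each six-membered ring closes as a metal-mediated formal [4+2] in which the four diene carbons and the two alkyne carbons become the ring. The two alkynes are kept apart by the seven-atom ester tether and should react independently, through monoadducts 6 and 7, to give 8 with four new C–C bonds and two new rings. No stereocentre is created, and because diene 5 is symmetrical both orientations of addition give the same ring, with the two methoxy groups necessarily on adjacent carbons that become C3 and C4 of the arene. The selectivity needed is chemoselectivity for the cross [4+2] over alkyne cyclotrimerisation and diene homo-coupling, which the chelating bisphosphine, the excess of diene and the slow addition of 4 should secure, while the ester is a spectator. The acid-labile enol ethers of 8 are protected by the amine-buffered filtration, and the crude material is taken on directly.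

Step 3
Reactants: 8 3-(4,5-dimethoxycyclohexa-1,4-dien-1-yl)propyl 3-(4,5-dimethoxycyclohexa-1,4-dien-1-yl)propanoate
Product: 11 3-(3,4-dimethoxyphenyl)propyl 3-(3,4-dimethoxyphenyl)propanoate, via acyl-side monoarene 9 (not isolated), via alkoxy-side monoarene 10 (not isolated)
Conditions: DDQ (2,3-dichloro-5,6-dicyano-1,4-benzoquinone, 2.2 equiv), toluene, 0 °C to rt; aq NaHCO3 wash
Reagents that add atoms: none
Why: Oxidative aromatisation of 1,4-cyclohexadienes by a high-potential quinone, in which DDQ abstracts hydride from a ring CH2 that is doubly allylic and flanked by an enol ether, the oxygen-stabilised cyclohexadienyl cation loses a proton to give the arene, and at room temperature with only a slight excess of oxidant the ester and the benzylic CH2 groups should survive.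

**Compound list**

1 | pent-4-ynoic acid | C#CCCC(=O)O | starting material
2 | pent-4-yn-1-ol | C#CCCCO | starting material
3 | N,N'-dicyclohexyl-O-(pent-4-ynoyl)isourea | C#CCCC(=O)OC(=NC1CCCCC1)NC1CCCCC1 | intermediate
4 | pent-4-yn-1-yl pent-4-ynoate | C#CCCCOC(=O)CCC#C | intermediate
5 | 2,3-dimethoxybuta-1,3-diene | C=C(OC)C(=C)OC | starting material
6 | pent-4-yn-1-yl 3-(4,5-dimethoxycyclohexa-1,4-dien-1-yl)propanoate | C#CCCCOC(=O)CCC1=CCC(OC)=C(OC)C1 | intermediate
7 | 3-(4,5-dimethoxycyclohexa-1,4-dien-1-yl)propyl pent-4-ynoate | C#CCCC(=O)OCCCC1=CCC(OC)=C(OC)C1 | intermediate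
8 | 3-(4,5-dimethoxycyclohexa-1,4-dien-1-yl)propyl 3-(4,5-dimethoxycyclohexa-1,4-dien-1-yl)propanoate | COC1=C(OC)CC(CCCOC(=O)CCC2=CCC(OC)=C(OC)C2)=CC1 | intermediate
9 | 3-(4,5-dimethoxycyclohexa-1,4-dien-1-yl)propyl 3-(3,4-dimethoxyphenyl)propanoate | COC1=C(OC)CC(CCCOC(=O)CCc2ccc(OC)c(OC)c2)=CC1 | intermediate
10 | 3-(3,4-dimethoxyphenyl)propyl 3-(4,5-dimethoxycyclohexa-1,4-dien-1-yl)propanoate | COc1ccc(CCCOC(=O)CCC2=CCC(OC)=C(OC)C2)cc1OC | intermediate
11 | 3-(3,4-dimethoxyphenyl)propyl 3-(3,4-dimethoxyphenyl)propanoate | COc1ccc(CCCOC(=O)CCc2ccc(OC)c(OC)c2)cc1OC | target

**Step count**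

Total steps: 3. Longest linear sequence: 3 steps (1 → 4 → 8 → 11).

**Steps most likely to fail**

Step 2. The Lewis-acidic ZnI2 may trigger oligomerisation of the electron-rich diene or degrade the enol ethers of the adducts. The reaction may stall after the first ring closure. Because each molecule of 4 carries two alkynes, intermolecular alkyne oligomerisation would cross-link the material.

The fallback sets out from 1 (with 5) and rejoins the route at 11. It moves the ring construction ahead of ester formation and runs it on a monoalkyne, where each cycloaddition can be driven to completion on its own and cross-linking is impossible. Fischer esterification of 1 (MeOH, cat. H2SO4, reflux) should give methyl pent-4-ynoate F1. A single cobalt-catalysed [4+2] with 5 under the catalyst system of step 2 should give methyl 3-(4,5-dimethoxycyclohexa-1,4-dien-1-yl)propanoate F2. DDQ should aromatise this to methyl 3-(3,4-dimethoxyphenyl)propanoate F3, a robust ester that can be purified rigorously. One portion of F3 is saponified (LiOH, THF/H2O, then acidification) to 3-(3,4-dimethoxyphenyl)propanoic acid F4. The other portion is reduced (LiAlH4, THF, 0 °C) to 3-(3,4-dimethoxyphenyl)propan-1-ol F5. DCC/DMAP esterification of F4 with F5 should then give 11.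

Step 3. The hydroquinone formed from DDQ is acidic and may hydrolyse an enol ether before hydride abstraction takes place. Excess quinone may attack the benzylic CH2 groups of the electron-rich veratrole rings once they have formed. Alternatively one ring may remain unaromatised.

The fallback sets out from 8 and returns at 11. Hydride abstraction by a quinone is replaced by heterogeneous catalytic dehydrogenation: Pd/C in toluene at reflux, open to air or with an alkene as hydrogen acceptor. This is neutral, produces no acid and involves no electrophilic oxidant that could touch the product. It makes no compound outside the list (entry F0).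

Step 1. O-to-N acyl migration in O-acylisourea 3 may divert the acid into an unreactive N-acylurea. Residual urea may follow the product, and the low-molecular-weight ester may be lost on concentration.

The fallback sets out from 2 and 1 and returns at 4. It forms the alkyl C–O bond by SN2 displacement instead of the acyl C–O bond. Alcohol 2 is converted (TsCl, Et3N, cat. DMAP, CH2Cl2, 0 °C) into pent-4-yn-1-yl 4-methylbenzenesulfonate F6. Acid 1 is deprotonated with Cs2CO3 in DMF, and the caesium carboxylate is alkylated with F6 at about 50 °C to give 4.

**Further compounds**

F1 | step 2 | methyl pent-4-ynoate | C#CCCC(=O)OC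
F2 | step 2 | methyl 3-(4,5-dimethoxycyclohexa-1,4-dien-1-yl)propanoate | COC(=O)CCC1=CCC(OC)=C(OC)C1
F3 | step 2 | methyl 3-(3,4-dimethoxyphenyl)propanoate | COC(=O)CCc1ccc(OC)c(OC)c1
F4 | step 2 | 3-(3,4-dimethoxyphenyl)propanoic acid | OC(=O)CCc1ccc(OC)c(OC)c1
F5 | step 2 | 3-(3,4-dimethoxyphenyl)propan-1-ol | OCCCc1ccc(OC)c(OC)c1
F0 | step 3 | none | none
F6 | step 1 | pent-4-yn-1-yl 4-methylbenzenesulfonate | C#CCCCOS(=O)(=O)c1ccc(C)cc1
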